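**Assumption:** the SMILES contains no stereocentre and no configurationally fixed axis, so the target is a single achiral compound and no stereocontrol is needed. Quinuclidine N-oxide (step 2 reagent) is a known compound, made beforehand from quinuclidine and aqueous H2O2 and dried; it is not counted as a step.

## Retrosynthetic overview

1. Ring B is bought as 1,3,5-trimethoxybenzene 1; ethyl diazoacetate 2 supplies the two-carbon side chain (arylacetate 3, C-C bond).
2. Key disconnection: the C3'-O bond. The only free ring position of 3 is oxygenated (aryl triflate 4) and hydrolysis gives hydroxy acid 5; this desymmetrises ring B.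
3. Ring A is bought as phloroglucinol 6; the C4-C4a bond comes from acylation by 5 (deoxybenzoin 7).
4. Ring C is closed last: C2 comes from DMF (enaminone 8), then O1-C2 bond formation gives target 9.
5. Order of rings: B and A are present in 1 and 6; ring C is the only ring built (step 3).

## Route

Step 1
Reactants: 1 1,3,5-trimethoxybenzene; 2 ethyl diazoacetate
Product: 3 ethyl 2-(2,4,6-trimethoxyphenyl)acetate
Conditions: Rh2(OAc)4 (1 mol%), 1 (3 equiv), 2 added over 6 h, CH2Cl2, 25 °C; excess 1 recovered
Reagents that add atoms: none
Why: Formal aromatic C-H insertion of a rhodium carbenoid (Buchner-type chemistry diverted to substitution): the electrophilic carbenoid from 2 attacks the very electron-rich ring of 1 and the zwitterion (or methoxy-substituted norcaradiene) rearomatises by proton transfer; the three ring CH positions are equivalent, excess 1 and slow addition suppress carbene dimerisation and double alkylation, and no stereocentre is formed.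

Step 2
Reactants: 3 ethyl 2-(2,4,6-trimethoxyphenyl)acetate
Product: 5 2-(3-hydroxy-2,4,6-trimethoxyphenyl)acetic acid, via aryl triflate 4 (not isolated)
Conditions: anhydrous quinuclidine N-oxide (1.15 equiv), Tf2O (1.1 equiv), CH2Cl2, −78 °C, 15 min; then 3, −40 → 0 °C, 2 h; then 2 M aq NaOH (6 equiv), MeOH, 45 °C, argon, 3 h; HCl to pH 2
Reagents that add atoms: quinuclidine N-oxide, [O-][N+]12CCC(CC1)CC2 (the phenol oxygen); sodium hydroxide, [Na+].[OH-] (the OH oxygen of the carboxylic acid); trifluoromethanesulfonic anhydride, O=S(=O)(OS(=O)(=O)C(F)(F)F)C(F)(F)F (the triflyl group of 4 only)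
Why: Proposed new method: electrophilic aromatic C-H triflyloxylation by an N-(sulfonyloxy)ammonium salt, a reagent class not yet used as an oxygen electrophile; O-triflylation of the N-oxide gives a cation whose oxygen lies between a sulfonyl group and a quaternary bridgehead nitrogen that can neither accept a nucleophile nor undergo Polonovski elimination, so the arene of 3 attacks oxygen at C3 (equivalent to C5, ortho/ortho/para to the three methoxy groups), quinuclidine leaves and takes up the arenium proton, and the deactivating OTf group of 4 blocks a second oxygenation and quinone formation until NaOH cleaves the triflate S-O bond and saponifies the ester in the same flask; the closest known reaction types are arene fluorination by N-fluoroammonium salts (amine leaving group) and arene C-H sulfonyloxylation by bis(sulfonyl) peroxides; no stereocentre is formed.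

Step 3
Reactants: 5 2-(3-hydroxy-2,4,6-trimethoxyphenyl)acetic acid; 6 phloroglucinol
Product: 9 5,7-dihydroxy-3-(3-hydroxy-2,4,6-trimethoxyphenyl)-4H-chromen-4-one, via deoxybenzoin 7 (not isolated), via enaminone 8 (not isolated)
Conditions: BF3·OEt2 (8 equiv, as solvent), 85 °C, 2 h; cool to 10 °C, DMF; MsCl (3 equiv) in DMF, 50 → 75 °C, 2 h; aq NaOAc, recrystallise
Reagents that add atoms: N,N-dimethylformamide, CN(C)C=O (C2 of the chromone)
Why: Friedel-Crafts acylation of symmetric phloroglucinol (only one regioisomer possible), then Vilsmeier-type aminomethylenation of the activated methylene of 7 and ring closure by addition-elimination of the ortho phenol oxygen on the enaminone carbon of 8 with loss of dimethylamine (O1-C2 bond); this is the established one-pot BF3·OEt2/DMF/MsCl isoflavone synthesis, which tolerates free phenols, and no stereocentre is formed.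

## Compound list

1 | 1,3,5-trimethoxybenzene | COc1cc(OC)cc(OC)c1 | starting material
2 | ethyl diazoacetate | CCOC(=O)C=[N+]=[N-] | starting material
3 | ethyl 2-(2,4,6-trimethoxyphenyl)acetate | CCOC(=O)Cc1c(OC)cc(OC)cc1OC | intermediate
4 | ethyl 2-[2,4,6-trimethoxy-3-(trifluoromethanesulfonyloxy)phenyl]acetate | CCOC(=O)Cc1c(OC)cc(OC)c(OS(=O)(=O)C(F)(F)F)c1OC | intermediate (not isolated)
5 | 2-(3-hydroxy-2,4,6-trimethoxyphenyl)acetic acid | OC(=O)Cc1c(OC)cc(OC)c(O)c1OC | intermediate
6 | phloroglucinol (benzene-1,3,5-triol) | Oc1cc(O)cc(O)c1 | starting material
7 | 2-(3-hydroxy-2,4,6-trimethoxyphenyl)-1-(2,4,6-trihydroxyphenyl)ethan-1-one | O=C(Cc1c(OC)cc(OC)c(O)c1OC)c1c(O)cc(O)cc1O | intermediate (not isolated)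
8 | 3-(dimethylamino)-2-(3-hydroxy-2,4,6-trimethoxyphenyl)-1-(2,4,6-trihydroxyphenyl)prop-2-en-1-one (push-pull alkene, geometry not fixed) | CN(C)C=C(c1c(OC)cc(OC)c(O)c1OC)C(=O)c1c(O)cc(O)cc1O | intermediate (not isolated)
9 | 5,7-dihydroxy-3-(3-hydroxy-2,4,6-trimethoxyphenyl)-4H-chromen-4-one (achiral) | COc1cc(OC)c(-c2coc3cc(O)cc(O)c3c2=O)c(OC)c1O | target

## Step count and risk

Total steps: 3. Longest linear sequence: 3 (1 → 3 → 5 → 9).

Steps most likely to fail, in order:

**Step 2 (the proposed new oxygenation).** The reagent may decompose before it reacts, or act as a one-electron oxidant towards the electron-rich ring. The fallback uses known chemistry and sets out from 3. Bromination with NBS (MeCN, 0 °C) at the only free ring position gives ethyl 2-(3-bromo-2,4,6-trimethoxyphenyl)acetate F2. Palladium-catalysed hydroxylation of the aryl bromide with KOH (Pd2(dba)3, tBuXPhos, 1,4-dioxane/H2O, 100 °C, argon) also hydrolyses the ester in the same flask; acidification gives 5, where the route is rejoined.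

**Step 3 (one-pot acylation and ring closure).** The electron-rich ring B could be formylated by the iminium reagent, or the acid could acylate itself. The acylphloroglucinol ring A, which is at least as nucleophilic, is known to survive these conditions, so the risk is moderate. The fallback sets out from 5 and 6 and splits the domino into two isolated operations. Acylation alone (BF3·OEt2, 85 °C, aqueous NaOAc work-up) gives 7, which is isolated. Neutral condensation of 7 with N,N-dimethylformamide dimethyl acetal (THF, 60 °C) gives 8 with no electrophilic iminium salt present, and warming in AcOH closes ring C to give 9. No compound outside the list is made (F0).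

**Step 1 (carbenoid C-H functionalisation).** Carbene dimerisation, cycloheptatriene formation or double alkylation may lower the yield. The fallback sets out from 1. Friedel-Crafts acylation with ethyl chlorooxoacetate (TiCl4, CH2Cl2, −20 °C) gives ethyl 2-oxo-2-(2,4,6-trimethoxyphenyl)acetate F1. Ionic hydrogenation of the aryl ketone to the methylene (Et3SiH, TFA, 25 °C) gives 3, where the route is rejoined.

## Further compounds

F1 | step 1 | ethyl 2-oxo-2-(2,4,6-trimethoxyphenyl)acetate | CCOC(=O)C(=O)c1c(OC)cc(OC)cc1OC
F2 | step 2 | ethyl 2-(3-bromo-2,4,6-trimethoxyphenyl)acetate | CCOC(=O)Cc1c(OC)cc(OC)c(Br)c1OC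
F0 | step 3 | none | none
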